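**Retrosynthetic overview**

1. Feature: in the pyran ring O–Ca–Cb–Cc–C3=C4 of quinolone B, Ca (the O–CH carbon on C3 of quinolone A) and the C4 oxygen of quinolone B are 1,5-related through Cb (ring-fusion CH next to C(CH3)2), Cc (CH with the side chain) and C3 of quinolone B. This ring is therefore the reduced cyclic hemiketal of a 1,5-dicarbonyl unit.
2. Late stage: the tertiary alcohol comes from an isobutenyl group by Markovnikov hydration, and Ca–H from the hemiketal Ca–OH by ionic reduction.
3. Key disconnection: C3(B)–Cc and O–Ca, a formal [3+3] annulation of 4-hydroxyquinolone 1 with the exocyclic dienone 8.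
4. Dienone 8 comes from ring ketone 4 and 3-methylbut-2-enal 5 by aldol condensation; 4 comes from 1 and 3-methylbut-2-enoic acid 2 by acylation and oxa-Michael closure.
5. Ring order: both quinolone nuclei are bought as 1; the gem-dimethyl pyranone ring closes in step 1, the second pyran ring in step 3, and it is fixed as a cyclic ether in step 4.

Key step: step 3

Assumption: the sense of induction of the quinine-derived squaramide at Cc is assigned by analogy with related enone additions; should it deliver the antipode, the quinidine-derived pseudo-enantiomer is used without other change.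

Target descriptors used below: Ca S, Cb R, Cc R (Ca–H and Cb–H cis; Cb–H and Cc–H trans).

**Route**

Step 1
Reactants: 1 4-hydroxy-1-methylquinolin-2(1H)-one; 2 3-methylbut-2-enoic acid
Product: 4 2,2,6-trimethyl-2,3-dihydro-4H-pyrano[3,2-c]quinoline-4,5(6H)-dione (ring ketone), via acylquinolone 3 (not isolated)
Conditions: Eaton's reagent (P2O5/MeSO3H), 70 °C
Reagents that add atoms: none
Why: Friedel–Crafts-type C3 acylation of the vinylogous acid by the activated acid gives enone 3, whose 4-OH closes onto the β,β-dimethyl enone by acid-catalysed oxa-Michael addition, the same acylation–cyclisation that converts phenols into 2,2-dimethylchroman-4-ones; no stereocentre is formed.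

Step 2
Reactants: 4 ring ketone; 5 3-methylbut-2-enal
Product: 8 (3Z)-2,2,6-trimethyl-3-(3-methylbut-2-en-1-ylidene)-2,3-dihydro-4H-pyrano[3,2-c]quinoline-4,5(6H)-dione (dienone), via aldol adduct 6 (not isolated), via aldol acetate 7 (not isolated)
Conditions: LiHMDS, THF, −78 °C; 5; Ac2O, −78 → 0 °C; DBU, rt
Reagents that add atoms: none
Why: Directed aldol condensation: C3 is the only enolisable position of 4, the lithium enolate should be stable at −78 °C towards β-elimination of the ring oxygen and adds 1,2 to the enal, the aldolate is trapped as acetate 7, and DBU effects E1cB loss of acetate to the cross-conjugated dienone, whose Z geometry (isobutenyl syn to C4=O) avoids A(1,3) strain with the C2 gem-dimethyl group.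

Step 3
Reactants: 8 dienone; 1 4-hydroxy-1-methylquinolin-2(1H)-one (1.2 equiv)
Product: 10 pentacyclic hemiketal with OH on Ca and isobutenyl on Cc (Ca S/Cb S/Cc R), via keto adduct 9 (not isolated)
Conditions: quinine-derived 3,5-bis(trifluoromethyl)phenyl squaramide (10 mol%), CH2Cl2, rt
Reagents that add atoms: none
Why: The quinuclidine nitrogen deprotonates the vinylogous acid 1 while the squaramide N–H bonds hold the peri-disposed C4/C5 carbonyl pair of 8; C3 of the quinolonate adds to the exocyclic β-carbon (Cc), the enol is protonated at Cb to give 9, and the 4-OH of the new quinolone adds to the Ca ketone. The closest known reaction type is the squaramide- or thiourea-catalysed Michael addition–hemiketalisation of 4-hydroxycoumarins and 4-hydroxyquinolin-2-ones with enones (asymmetric warfarin-type synthesis). The pyran ring O–Ca–Cb–Cc–C3=C4 closes by 6-exo-trig attack of oxygen on the carbonyl group. Cc is set by the catalyst, which shields one face of the bound dienone; Cb is set under thermodynamic control, because it stays enolisable through 9 and the hemiketal with the Cc isobutenyl group trans to the C(CH3)2 branch on Cb should be lowest in energy; the hemiketal carbon Ca is labile and its configuration is lost in step 4. The step needs 1,4- over 1,6-addition, secured by the fully substituted δ-carbon of the dienone, C- over O-alkylation, secured by the soft C3 nucleophile, and closure through the 4-oxygen and not the amide oxygen, secured by reversible hemiketal formation and the greater stability of the N-methyl-2-quinolone form.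

Step 4
Reactants: 10 pentacyclic hemiketal
Product: 11 cis-fused pentacyclic ether with isobutenyl on Cc (Ca S/Cb R/Cc R)
Conditions: Et3SiH, BF3·OEt2, CH2Cl2, −78 → −30 °C
Reagents that add atoms: none
Why: Reductive deoxygenation of a hemiketal by ionic hydrogenation: BF3 ionises 10 to an oxocarbenium ion at Ca that is delocalised into the enol ether of quinolone A, and Et3SiH should deliver hydride on the face of the Cb–H, anti to the pseudo-axial methyl of the neighbouring C(CH3)2 group, which sets Ca and the cis ring fusion while the trisubstituted alkene is left alone at low temperature.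

Step 5
Reactants: 11 cis-fused pentacyclic ether
Product: 12 CNP0202276.1 (Ca S/Cb R/Cc R; side chain CH2C(CH3)2OH)
Conditions: Co(acac)2 (20 mol%), PhSiH3, O2 (1 atm), THF, rt; aq. Na2S2O3
Reagents that add atoms: dioxygen, O=O
Why: Mukaiyama hydration: the cobalt hydride transfers a hydrogen atom to the CH end of the isobutenyl group, the tertiary radical is trapped by O2 and the peroxide is reduced by the silane to the Markovnikov tertiary alcohol, while the tetrasubstituted, electron-poor quinolone double bonds and the three stereocentres are not touched.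

**Compound list**

1 | 4-hydroxy-1-methylquinolin-2(1H)-one | Cn1c(=O)cc(O)c2ccccc21 | starting material
2 | 3-methylbut-2-enoic acid | CC(C)=CC(=O)O | starting material
3 | 4-hydroxy-1-methyl-3-(3-methylbut-2-enoyl)quinolin-2(1H)-one | Cn1c(=O)c(C(=O)C=C(C)C)c(O)c2ccccc21 | intermediate (not isolated)
4 | 2,2,6-trimethyl-2,3-dihydro-4H-pyrano[3,2-c]quinoline-4,5(6H)-dione | Cn1c(=O)c2c(c3ccccc31)OC(C)(C)CC2=O | intermediate
5 | 3-methylbut-2-enal | CC(C)=CC=O | starting material
6 | 3-(1-hydroxy-3-methylbut-2-en-1-yl)-2,2,6-trimethyl-2,3-dihydro-4H-pyrano[3,2-c]quinoline-4,5(6H)-dione, formed as its lithium alkoxide, diastereomer mixture | Cn1c(=O)c2c(c3ccccc31)OC(C)(C)C(C(O)C=C(C)C)C2=O | intermediate (not isolated)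
7 | acetate of 6, diastereomer mixture | Cn1c(=O)c2c(c3ccccc31)OC(C)(C)C(C(OC(C)=O)C=C(C)C)C2=O | intermediate (not isolated)
8 | (3Z)-2,2,6-trimethyl-3-(3-methylbut-2-en-1-ylidene)-2,3-dihydro-4H-pyrano[3,2-c]quinoline-4,5(6H)-dione | Cn1c(=O)c2c(c3ccccc31)OC(C)(C)/C(=C/C=C(C)C)C2=O | intermediate
9 | (3S)-3-[(1R)-1-(4-hydroxy-1-methyl-2-oxo-1,2-dihydroquinolin-3-yl)-3-methylbut-2-en-1-yl]-2,2,6-trimethyl-2,3-dihydro-4H-pyrano[3,2-c]quinoline-4,5(6H)-dione, open keto tautomer of 10 | Cn1c(=O)c2c(c3ccccc31)OC(C)(C)[C@@H](C2=O)[C@@H](C=C(C)C)c1c(O)c2ccccc2n(C)c1=O | intermediate (not isolated)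
10 | pentacyclic hemiketal: two N-methyl-pyrano[3,2-c]quinolin-5-one units sharing the Ca–Cb bond, OH on Ca drawn cis to Cb–H (anomers interconvert), isobutenyl on Cc trans to the C(CH3)2 branch; Ca S, Cb S, Cc R | Cn1c(=O)c2c(c3ccccc31)OC(C)(C)[C@H]1[C@]2(O)Oc2c(c(=O)n(C)c3ccccc23)[C@@H]1C=C(C)C | intermediate
11 | cis-fused pentacyclic ether, Ca–H cis to Cb–H, isobutenyl on Cc; Ca S, Cb R, Cc R | Cn1c(=O)c2c(c3ccccc31)OC(C)(C)[C@H]1[C@@H]2Oc2c(c(=O)n(C)c3ccccc23)[C@@H]1C=C(C)C | intermediate
12 | CNP0202276.1, cis-fused pentacyclic ether with 2-hydroxy-2-methylpropyl on Cc; Ca S, Cb R, Cc R | Cn1c(=O)c2c(c3ccccc31)OC(C)(C)[C@H]1[C@@H]2Oc2c(c(=O)n(C)c3ccccc23)[C@@H]1CC(C)(C)O | target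

**Step count**

Total steps: 5. Longest linear sequence: 5 steps (1 → 4 → 8 → 10 → 11 → 12); compound 1 enters a second time in step 3.

**Steps most likely to fail**

Step 3 (key step). The conjugate addition may be slow, because the acceptor is α-branched, flanked by a quaternary carbon and deactivated by vinylogous-ester donation, and the cis-dienone may rest partly in a reversible 6π-oxa-electrocyclised form. Facial selectivity at Cc may also be poor, or Cb may not fully equilibrate. Fallback: setting out from 8 and 1, an achiral base (DABCO, EtOH, 60 °C) should drive the same Michael addition–hemiketalisation without any demand on facial control and give the racemic hemiketal F1. Reduction with Et3SiH and BF3·OEt2 as in step 4 should give the racemic cis-fused isobutenyl ether F2. Preparative chromatography on a chiral stationary phase (SFC) then separates the enantiomers, and the route is rejoined at 11.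

Step 4. Hydride may be delivered to the wrong face of the oxocarbenium ion. The cation may lose the Cb proton to a 4H-pyran enol ether, with scrambling of Cb on reprotonation. The open keto tautomer may be over-reduced. Fallback: setting out from 10, which reacts through its open tautomer 9, TsCl and Et3N in CH2Cl2 should sulfonylate the acidic quinolone 4-OH and give the keto tosylate F3. Luche reduction (NaBH4, CeCl3·7H2O, MeOH, −20 °C) should add hydride to the ketone anti to the pseudo-axial methyl group and give the alcohol tosylate F4 with the carbinol H cis to Cb–H. K2CO3 in DMF then closes the pyran by intramolecular addition–elimination of the alkoxide at C4 of the 4-tosyloxyquinolin-2-one. The C–O bond at Ca is not broken, so its configuration is retained, and the route is rejoined at 11.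

Step 2. The enolate may eliminate the ring oxygen (retro-oxa-Michael ring opening), the enal may be deprotonated at its γ-position, or the elimination may give a mixture of alkene isomers. Fallback: setting out from 4, soft enolisation with TMSOTf and Et3N in CH2Cl2 at 0 °C should give the trimethylsilyl enol ether F5 without a free enolate. Mukaiyama aldol addition to 5 (BF3·OEt2, CH2Cl2, −78 °C) should give aldol 6 after work-up, and acid-catalysed dehydration (cat. TsOH, benzene, rt) returns the route at 8. A geometric mixture would be equilibrated with catalytic iodine.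

**Further compounds**

F1 | step 3 | racemic pentacyclic hemiketal (rac-10, both enantiomers shown) | Cn1c(=O)c2c(c3ccccc31)OC(C)(C)[C@H]1[C@]2(O)Oc2c(c(=O)n(C)c3ccccc23)[C@@H]1C=C(C)C.Cn1c(=O)c2c(c3ccccc31)OC(C)(C)[C@@H]1[C@@]2(O)Oc2c(c(=O)n(C)c3ccccc23)[C@H]1C=C(C)C
F2 | step 3 | racemic cis-fused isobutenyl pentacyclic ether (rac-11, both enantiomers shown) | Cn1c(=O)c2c(c3ccccc31)OC(C)(C)[C@H]1[C@@H]2Oc2c(c(=O)n(C)c3ccccc23)[C@@H]1C=C(C)C.Cn1c(=O)c2c(c3ccccc31)OC(C)(C)[C@@H]1[C@H]2Oc2c(c(=O)n(C)c3ccccc23)[C@H]1C=C(C)C
F3 | step 4 | 4-O-tosylate of keto adduct 9 | Cn1c(=O)c2c(c3ccccc31)OC(C)(C)[C@@H](C2=O)[C@@H](C=C(C)C)c1c(OS(=O)(=O)c2ccc(C)cc2)c2ccccc2n(C)c1=O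
F4 | step 4 | alcohol from ketone reduction of F3, carbinol H cis to Cb–H | Cn1c(=O)c2c(c3ccccc31)OC(C)(C)[C@@H]([C@@H]2O)[C@@H](C=C(C)C)c1c(OS(=O)(=O)c2ccc(C)cc2)c2ccccc2n(C)c1=O
F5 | step 2 | 2,2,6-trimethyl-4-(trimethylsilyloxy)-2H-pyrano[3,2-c]quinolin-5(6H)-one (silyl enol ether of 4) | Cn1c(=O)c2c(c3ccccc31)OC(C)(C)C=C2O[Si](C)(C)C
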